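**Plan**
- Retrosynthesis: the quinone goes back to a 1,4-dimethoxyarene and the diol to an acetonide. The chain is then cut at C1′–C2′ (ring CH2 to olefinic CH, together with C3′–CH3), at C5′–C6′ (with C7′–CH3) and at C8′–C9′. The C10′/C11′ oxygens go back to nerol.
- Enabling feature: C2′=C3′ (and again C6′=C7′) is an E-trisubstituted olefin with its methyl on the inner carbon, cis to the next CH2, and its only vinylic H on C2′. C2′ is bound through the benzylic C1′ to ring carbon C2, next to the C1 carbonyl. This is the imprint of syn Me–Al addition across a terminal C2′≡C3′ alkyne followed by exchange of Al for a benzylic carbon.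
- Forward, tail to head: nerol → epoxy alcohol → triol → terminal epoxide → propargylation (C8′–C9′) → acetonide → carboalumination/iodination and homopropargylzinc coupling (C6′=C7′, C5′–C6′) → terminal enyne. The arene partner comes in three steps from 4-methoxy-2-methylphenol.
- Key event: one-pot methylalumination of the enyne and nickel-catalysed coupling with the benzylic chloride makes C3′–CH3, the E olefin and C1′–C2′ in one operation. Oxidative demethylation and acetonide hydrolysis finish the route; no ring is built.
- Stereochemistry: C10′ and C11′ come from Sharpless epoxidation of nerol (D-tartrate) and acid hydrolysis with inversion at the tertiary carbon, which gives the threo R,R diol. Both E olefins come from syn carbometalation and stereoretentive coupling.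

Key step: step 11

Remark: ring atoms are numbered C1–C6 (C1 is the carbonyl flanked by the two substituted carbons) and side-chain atoms C1′–C16′ from the ring outward. Nerol, 4-methoxy-2-methylphenol and (4-bromobut-1-yn-1-yl)trimethylsilane are assumed to be purchasable.

**Route**

Step 1
Reactants: 1 nerol, (2Z)-3,7-dimethylocta-2,6-dien-1-ol
Product: 2 [(2R,3S)-3-methyl-3-(4-methylpent-3-en-1-yl)oxiran-2-yl]methanol
Conditions: Ti(OiPr)4 (10 mol %), D-(−)-diethyl tartrate (12 mol %), t-BuOOH (2 equiv, decane solution), 4 Å molecular sieves, CH2Cl2, −20 °C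
Reagents that add atoms: tert-butyl hydroperoxide, CC(C)(C)OO
Why: Sharpless asymmetric epoxidation delivers oxygen only to the allylic C2=C3 olefin (the remote trisubstituted olefin has no directing hydroxyl), and the D-tartrate ligand sets C2 (R) and C3 (S) together by face selection on the Z olefin.

Step 2
Reactants: 2 [(2R,3S)-3-methyl-3-(4-methylpent-3-en-1-yl)oxiran-2-yl]methanol
Product: 3 (2R,3R)-3,7-dimethyloct-6-ene-1,2,3-triol
Conditions: HClO4 (cat.), THF/H2O, 0 °C → rt
Reagents that add atoms: water, O
Why: Acid-catalysed epoxide hydrolysis should let water attack the tertiary C3 (the carbon best able to carry positive charge and remote from the electron-withdrawing CH2OH) from the back side, so C3 is inverted (S → R) while C2 keeps its C–O bond, which converts the cis epoxide into the threo (R,R) diol.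

Step 3
Reactants: 3 (2R,3R)-3,7-dimethyloct-6-ene-1,2,3-triol
Product: 5 (2R)-6-methyl-2-[(2R)-oxiran-2-yl]hept-5-en-2-ol, via primary tosylate 4 (not isolated)
Conditions: TsCl (1.05 equiv), Et3N, Bu2SnO (2 mol %), CH2Cl2, 0 °C; then K2CO3, MeOH, 0 °C, short reaction time
Reagents that add atoms: none
Why: Tin-acetal-catalysed sulfonylation is selective for the primary hydroxyl of the terminal 1,2-diol, and the neighbouring secondary alkoxide then closes the oxirane by intramolecular Williamson displacement at C1, so neither stereocenter is touched and the cold, brief base treatment limits epoxide migration.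

Step 4
Reactants: 5 (2R)-6-methyl-2-[(2R)-oxiran-2-yl]hept-5-en-2-ol
Product: 6 (5R,6R)-6,10-dimethylundec-9-en-1-yne-5,6-diol
Conditions: allenylmagnesium bromide (3 equiv, from propargyl bromide, Mg, ZnBr2 cat.), Et2O, −78 → 0 °C; aq. NH4Cl
Reagents that add atoms: allenylmagnesium bromide, C=C=C[Mg]Br
Why: After one equivalent has deprotonated the tertiary hydroxyl, the allenyl Grignard reagent should open the magnesium-chelated terminal epoxide at its CH2 carbon through its γ-carbon (SE2′ epoxide ring-opening), which installs the but-3-ynyl chain (C8′–C9′ bond) and leaves both carbinol centers unchanged.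

Step 5
Reactants: 6 (5R,6R)-6,10-dimethylundec-9-en-1-yne-5,6-diol
Product: 7 (4R,5R)-4-(but-3-yn-1-yl)-2,2,5-trimethyl-5-(4-methylpent-3-en-1-yl)-1,3-dioxolane
Conditions: 2,2-dimethoxypropane, pyridinium p-toluenesulfonate (cat.), CH2Cl2, rt
Reagents that add atoms: 2,2-dimethoxypropane, COC(C)(C)OC
Why: Acid-catalysed transacetalization closes the isopropylidene acetal on the vicinal secondary/tertiary diol without breaking either C–O bond, masking the diol against organoaluminum reagents and tetravalent cerium later on.

Step 6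
Reactants: 7 (4R,5R)-4-(but-3-yn-1-yl)-2,2,5-trimethyl-5-(4-methylpent-3-en-1-yl)-1,3-dioxolane
Product: 9 (4R,5R)-4-[(3E)-4-iodo-3-methylbut-3-en-1-yl]-2,2,5-trimethyl-5-(4-methylpent-3-en-1-yl)-1,3-dioxolane, via alkenylalane 8 (not isolated)
Conditions: Me3Al (2.5 equiv), Cp2ZrCl2 (0.25 equiv), CH2Cl2, 0 °C → rt; then I2, THF, −30 → 0 °C
Reagents that add atoms: trimethylaluminum, C[Al](C)C; iodine, II
Why: Negishi zirconium-catalysed carboalumination adds methyl and aluminum syn across the terminal alkyne with methyl on the internal carbon (C7′), and iodinolysis of the C–Al bond with retention should give the E iodide, while the trisubstituted olefin and the acetal are expected to stay intact at this temperature.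

Step 7
Reactants: 9 (4R,5R)-4-[(3E)-4-iodo-3-methylbut-3-en-1-yl]-2,2,5-trimethyl-5-(4-methylpent-3-en-1-yl)-1,3-dioxolane; 10 (4-bromobut-1-yn-1-yl)trimethylsilane
Product: 13 (4R,5R)-2,2,5-trimethyl-4-[(3E)-3-methyloct-3-en-7-yn-1-yl]-5-(4-methylpent-3-en-1-yl)-1,3-dioxolane, via homopropargylzinc bromide 11 (not isolated), via silyl enyne 12 (not isolated)
Conditions: 10, Zn dust, LiCl, THF, 40 °C; then 9, PdCl2(dppf) (3 mol %), THF, rt; then K2CO3, MeOH, rt
Reagents that add atoms: none
Why: Zinc insertion into the primary bromide gives an alkylzinc that should undergo Negishi coupling with the alkenyl iodide with retention of the E geometry (the bidentate phosphine suppresses β-hydride elimination), and methanolysis then removes the alkynyl silyl group to unveil the terminal alkyne.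

Step 8
Reactants: 14 4-methoxy-2-methylphenol
Product: 16 2-(hydroxymethyl)-4-methoxy-6-methylphenol, via benzodioxaborin 15 (not isolated)
Conditions: PhB(OH)2 (1.1 equiv), (CH2O)n, EtCO2H (cat.), toluene, reflux with water removal; then propane-1,3-diol, THF, rt
Reagents that add atoms: formaldehyde (as paraformaldehyde), C=O
Why: In the boronate-templated ortho-hydroxymethylation of phenols the aryl borate delivers formaldehyde intramolecularly to the only free ortho position (para is blocked by OMe), and transesterification with the diol releases the saligenin without over-condensation.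

Step 9
Reactants: 16 2-(hydroxymethyl)-4-methoxy-6-methylphenol
Product: 17 (2,5-dimethoxy-3-methylphenyl)methanol
Conditions: MeI (1.2 equiv), K2CO3, acetone, reflux
Reagents that add atoms: iodomethane, CI
Why: Williamson etherification under carbonate conditions should methylate only the phenoxide, because the benzylic alcohol is not deprotonated by K2CO3.

Step 10
Reactants: 17 (2,5-dimethoxy-3-methylphenyl)methanol
Product: 18 1-(chloromethyl)-2,5-dimethoxy-3-methylbenzene
Conditions: SOCl2, CH2Cl2, 0 °C → rt
Reagents that add atoms: thionyl chloride, ClS(Cl)=O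
Why: Chlorodehydroxylation through the chlorosulfite converts the electron-rich benzylic alcohol into the chloride under non-aqueous conditions that leave the aryl methyl ethers untouched.

Step 11
Reactants: 13 (4R,5R)-2,2,5-trimethyl-4-[(3E)-3-methyloct-3-en-7-yn-1-yl]-5-(4-methylpent-3-en-1-yl)-1,3-dioxolane; 18 1-(chloromethyl)-2,5-dimethoxy-3-methylbenzene
Product: 20 (4R,5R)-4-[(3E,7E)-9-(2,5-dimethoxy-3-methylphenyl)-3,7-dimethylnona-3,7-dien-1-yl]-2,2,5-trimethyl-5-(4-methylpent-3-en-1-yl)-1,3-dioxolane, via dienylalane 19 (not isolated)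
Conditions: Me3Al (2.0 equiv), Cp2ZrCl2 (0.25 equiv), ClCH2CH2Cl, 0 °C → rt; volatiles removed in vacuo; THF; 18 (0.9 equiv), NiCl2(PPh3)2 (3 mol %) pre-reduced with n-BuLi (6 mol %) to zerovalent nickel, rt
Reagents that add atoms: trimethylaluminum, C[Al](C)C
Why: Cp2ZrCl2/Me3Al generates an electrophilic methylzirconium species that adds Me–metal syn across the terminal C2′≡C3′ triple bond with methyl on the internal carbon C3′, and exchange to aluminum leaves the (E)-2-methylalk-1-enyl dimethylalane 19; zerovalent nickel then inserts into the benzylic C–Cl bond of 18, the alkenyl group transmetalates from aluminum with retention, and reductive elimination forms the C1′–C2′ bond. The closest known reaction type is the one-pot Negishi carboalumination/nickel-catalysed cross-coupling of alkenylalanes with benzylic chlorides. No ring is closed and no stereocenter is formed; the stereo-element created is the E geometry of C2′=C3′, which follows from syn carbometalation and the stereoretentive coupling. The step needs regioselectivity (aluminum on the terminal carbon), secured by the terminal alkyne itself, and chemoselectivity, secured because the two trisubstituted olefins are inert to carboalumination and an sp2 alkenyl group transfers from aluminum much faster than methyl. Excess Me3Al is stripped before the coupling and the temperature kept at or below rt so that the dioxolane is not attacked.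

Step 12
Reactants: 20 (4R,5R)-4-[(3E,7E)-9-(2,5-dimethoxy-3-methylphenyl)-3,7-dimethylnona-3,7-dien-1-yl]-2,2,5-trimethyl-5-(4-methylpent-3-en-1-yl)-1,3-dioxolane
Product: 21 2-{(2E,6E)-3,7-dimethyl-9-[(4R,5R)-2,2,5-trimethyl-5-(4-methylpent-3-en-1-yl)-1,3-dioxolan-4-yl]nona-2,6-dien-1-yl}-6-methylcyclohexa-2,5-diene-1,4-dione
Conditions: (NH4)2Ce(NO3)6 (2.2 equiv), MeCN/H2O, 0 °C, brief
Reagents that add atoms: water, O
Why: Oxidative demethylation by tetravalent cerium proceeds through the arene radical cation, which forms far more easily than an olefin radical cation, and water attack at the two methoxy-bearing carbons with loss of methanol should give the 2,6-disubstituted 1,4-benzoquinone while the short, cold exposure spares the acetonide.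

Step 13
Reactants: 21 2-{(2E,6E)-3,7-dimethyl-9-[(4R,5R)-2,2,5-trimethyl-5-(4-methylpent-3-en-1-yl)-1,3-dioxolan-4-yl]nona-2,6-dien-1-yl}-6-methylcyclohexa-2,5-diene-1,4-dione
Product: 22 2-[(2E,6E,10R,11R)-10,11-dihydroxy-3,7,11,15-tetramethylhexadeca-2,6,14-trien-1-yl]-6-methylcyclohexa-2,5-diene-1,4-dione
Conditions: AcOH/H2O/THF, 40 °C
Reagents that add atoms: none
Why: Mild acid-catalysed acetal hydrolysis should release the (10′R,11′R) diol without breaking either carbinol C–O bond, and the quinone and the trisubstituted olefins tolerate aqueous acetic acid.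

**Compound list**
1 | nerol, (2Z)-3,7-dimethylocta-2,6-dien-1-ol | CC(C)=CCC/C(C)=C\CO | starting material
2 | [(2R,3S)-3-methyl-3-(4-methylpent-3-en-1-yl)oxiran-2-yl]methanol | CC(C)=CCC[C@]1(C)O[C@@H]1CO | intermediate
3 | (2R,3R)-3,7-dimethyloct-6-ene-1,2,3-triol | CC(C)=CCC[C@@](C)(O)[C@H](O)CO | intermediate
4 | (2R,3R)-2,3-dihydroxy-3,7-dimethyloct-6-en-1-yl 4-methylbenzenesulfonate | CC(C)=CCC[C@@](C)(O)[C@H](O)COS(=O)(=O)c1ccc(C)cc1 | intermediate
5 | (2R)-6-methyl-2-[(2R)-oxiran-2-yl]hept-5-en-2-ol | CC(C)=CCC[C@@](C)(O)[C@H]1CO1 | intermediate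
6 | (5R,6R)-6,10-dimethylundec-9-en-1-yne-5,6-diol | CC(C)=CCC[C@@](C)(O)[C@H](O)CCC#C | intermediate
7 | (4R,5R)-4-(but-3-yn-1-yl)-2,2,5-trimethyl-5-(4-methylpent-3-en-1-yl)-1,3-dioxolane | CC(C)=CCC[C@@]1(C)OC(C)(C)O[C@@H]1CCC#C | intermediate
8 | dimethyl{(1E)-2-methyl-4-[(4R,5R)-2,2,5-trimethyl-5-(4-methylpent-3-en-1-yl)-1,3-dioxolan-4-yl]but-1-en-1-yl}alumane | CC(C)=CCC[C@@]1(C)OC(C)(C)O[C@@H]1CC/C(C)=C/[Al](C)C | intermediate
9 | (4R,5R)-4-[(3E)-4-iodo-3-methylbut-3-en-1-yl]-2,2,5-trimethyl-5-(4-methylpent-3-en-1-yl)-1,3-dioxolane | CC(C)=CCC[C@@]1(C)OC(C)(C)O[C@@H]1CC/C(C)=C/I | intermediate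
10 | (4-bromobut-1-yn-1-yl)trimethylsilane | C[Si](C)(C)C#CCCBr | starting material
11 | bromo[4-(trimethylsilyl)but-3-yn-1-yl]zinc | C[Si](C)(C)C#CCC[Zn]Br | intermediate
12 | trimethyl{(5E)-6-methyl-8-[(4R,5R)-2,2,5-trimethyl-5-(4-methylpent-3-en-1-yl)-1,3-dioxolan-4-yl]oct-5-en-1-yn-1-yl}silane | CC(C)=CCC[C@@]1(C)OC(C)(C)O[C@@H]1CC/C(C)=C/CCC#C[Si](C)(C)C | intermediate
13 | (4R,5R)-2,2,5-trimethyl-4-[(3E)-3-methyloct-3-en-7-yn-1-yl]-5-(4-methylpent-3-en-1-yl)-1,3-dioxolane | CC(C)=CCC[C@@]1(C)OC(C)(C)O[C@@H]1CC/C(C)=C/CCC#C | intermediate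
14 | 4-methoxy-2-methylphenol | COc1ccc(O)c(C)c1 | starting material
15 | 6-methoxy-8-methyl-2-phenyl-4H-1,3,2-benzodioxaborinine | COc1cc(C)c2OB(c3ccccc3)OCc2c1 | intermediate
16 | 2-(hydroxymethyl)-4-methoxy-6-methylphenol | COc1cc(C)c(O)c(CO)c1 | intermediate
17 | (2,5-dimethoxy-3-methylphenyl)methanol | COc1cc(C)c(OC)c(CO)c1 | intermediate
18 | 1-(chloromethyl)-2,5-dimethoxy-3-methylbenzene | COc1cc(C)c(OC)c(CCl)c1 | intermediate
19 | {(1E,5E)-2,6-dimethyl-8-[(4R,5R)-2,2,5-trimethyl-5-(4-methylpent-3-en-1-yl)-1,3-dioxolan-4-yl]octa-1,5-dien-1-yl}dimethylalumane | CC(C)=CCC[C@@]1(C)OC(C)(C)O[C@@H]1CC/C(C)=C/CC/C(C)=C/[Al](C)C | intermediate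
20 | (4R,5R)-4-[(3E,7E)-9-(2,5-dimethoxy-3-methylphenyl)-3,7-dimethylnona-3,7-dien-1-yl]-2,2,5-trimethyl-5-(4-methylpent-3-en-1-yl)-1,3-dioxolane | CC(C)=CCC[C@@]1(C)OC(C)(C)O[C@@H]1CC/C(C)=C/CC/C(C)=C/Cc1cc(OC)cc(C)c1OC | intermediate
21 | 2-{(2E,6E)-3,7-dimethyl-9-[(4R,5R)-2,2,5-trimethyl-5-(4-methylpent-3-en-1-yl)-1,3-dioxolan-4-yl]nona-2,6-dien-1-yl}-6-methylcyclohexa-2,5-diene-1,4-dione | CC(C)=CCC[C@@]1(C)OC(C)(C)O[C@@H]1CC/C(C)=C/CC/C(C)=C/CC2=CC(=O)C=C(C)C2=O | intermediate
22 | 2-[(2E,6E,10R,11R)-10,11-dihydroxy-3,7,11,15-tetramethylhexadeca-2,6,14-trien-1-yl]-6-methylcyclohexa-2,5-diene-1,4-dione | CC(C)=CCC[C@@](C)(O)[C@H](O)CC/C(C)=C/CC/C(C)=C/CC1=CC(=O)C=C(C)C1=O | target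

**Step count**
Total: 13 steps. Longest linear sequence: 10 steps (steps 1–7, then 11–13); steps 8–10 form the three-step arene branch.

**Steps most likely to fail**

Step 11 (key step). The risks are transfer of methyl instead of alkenyl to nickel, reductive dimerisation of the benzylic chloride, and carry-through of the minor carboalumination regioisomer, which cannot be removed at the alane stage. The fallback reverses the polarity, sets out from 13 and 18 and returns at 20. Compound 13 is carboaluminated and iodinated (Me3Al, Cp2ZrCl2; then I2) to the alkenyl iodide F1, which can be purified. Compound 18 is converted with Zn dust and LiCl in THF into the benzylzinc chloride F2. Negishi coupling of F1 with F2 under Pd(PPh3)4 catalysis should then give 20 with retention of the E geometry.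

Step 4. The risks are migration of the oxirane toward the neighbouring tertiary alkoxide (Payne-type equilibration), halide opening of the epoxide by MgBr2, and attack through the α-carbon of the reagent to give an allene. The fallback makes the C8′–C9′ bond before the diol is unveiled, sets out from 2 and returns at 6. Compound 2 is converted with Tf2O and 2,6-lutidine at −78 °C into the epoxy triflate F3. F3 is alkylated at C1 with lithiated 1-(trimethylsilyl)propyne (THF/DMPU, −78 °C) to give the silyl epoxy-enyne F4. Acid hydrolysis (HClO4, aqueous THF, inversion at the tertiary carbon) gives the silyl alkyne diol F5, and K2CO3 in MeOH removes the silyl group to give 6.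

Step 12. The risks are competing oxidation of the trisubstituted olefins and acid-induced loss of the acetonide followed by glycol cleavage by tetravalent cerium. The fallback moves the oxidation ahead of the coupling, sets out from 18 (with 13) and returns at 21. Compound 18 is oxidised with (NH4)2Ce(NO3)6 in MeCN/H2O to 2-(chloromethyl)-6-methyl-1,4-benzoquinone F6 while no olefin or acetal is present. F6 is then coupled with dienylalane 19 (made from 13 as in step 11) under zerovalent nickel catalysis (NiCl2(PPh3)2/n-BuLi, THF, −20 °C) to give 21 directly.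

Further compounds
F1 | step 11 | (4R,5R)-4-[(3E,7E)-8-iodo-3,7-dimethylocta-3,7-dien-1-yl]-2,2,5-trimethyl-5-(4-methylpent-3-en-1-yl)-1,3-dioxolane | CC(C)=CCC[C@@]1(C)OC(C)(C)O[C@@H]1CC/C(C)=C/CC/C(C)=C/I
F2 | step 11 | chloro(2,5-dimethoxy-3-methylbenzyl)zinc | COc1cc(C)c(OC)c(C[Zn]Cl)c1
F3 | step 4 | [(2R,3S)-3-methyl-3-(4-methylpent-3-en-1-yl)oxiran-2-yl]methyl trifluoromethanesulfonate | CC(C)=CCC[C@]1(C)O[C@@H]1COS(=O)(=O)C(F)(F)F
F4 | step 4 | trimethyl{5-[(2R,3S)-3-methyl-3-(4-methylpent-3-en-1-yl)oxiran-2-yl]pent-1-yn-1-yl}silane | CC(C)=CCC[C@]1(C)O[C@@H]1CCC#C[Si](C)(C)C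
F5 | step 4 | (5R,6R)-6,10-dimethyl-1-(trimethylsilyl)undec-9-en-1-yne-5,6-diol | CC(C)=CCC[C@@](C)(O)[C@H](O)CCC#C[Si](C)(C)C
F6 | step 12 | 2-(chloromethyl)-6-methylcyclohexa-2,5-diene-1,4-dione | ClCC1=CC(=O)C=C(C)C1=O
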